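**Retrosynthetic overview**
1. Numbering: ring A of the target is the dihydropyran O1–C2(CH3)–C3(C10H2OH)–C4(C8H2–C9O2R)–C5(CO2Me)=C6H. The plan rests on C4, which is shared by a formylacetate unit (C6, C5, CO2Me) and a three-carbon acyl unit (C4, C8, C9). This is the pattern left when an enal is joined to a 1,3-dicarbonyl compound.
2. After the silyl groups, the last disconnections are O1–C6 (ring A, closed last, by dehydration) and the C9–O bond to hydroxytyrosol. Both lead back to one enol lactone, ring B (O, C6, C5, C4, C8, C9; closed first), whose enol ester is both the activated C9 acyl group and the masked C6 formyl group.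
3. Ring B is cut at C4–C5 and C6O–C9 into the γ-branched enal 8 and methyl formylacetate 10 (oxidative carbene catalysis, sets C4).
4. Enal 8 comes from cross metathesis of a vinyl compound. That compound is made by copper-catalysed vinyl opening of (2S,3S)-2,3-epoxybutan-1-ol, itself obtained by Sharpless epoxidation of (E)-crotyl alcohol (sets C2 and C3).

Key step: step 7

Assumption: the (5aS,10bR) antipode of the triazolium salt is taken to leave the C4 Re face open; both antipodes are commercial, so a reversed sense would be met by exchanging the catalyst only.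

**Route**

Step 1
Reactants: 1 (E)-but-2-en-1-ol
Product: 2 [(2S,3S)-3-methyloxiran-2-yl]methanol
Conditions: Ti(OiPr)4 (5 mol%), L-(+)-diisopropyl tartrate (6 mol%), anhydrous tBuOOH, 4 Å MS, CH2Cl2, -20 °C; excess peroxide reduced with Me2S, non-aqueous work-up, distillation
Reagents that add atoms: tert-butyl hydroperoxide, CC(C)(C)OO
Why: Sharpless asymmetric epoxidation, in which the titanium complex of the L-(+)-tartrate delivers oxygen to the face of the E-allylic alcohol that gives the (2S,3S)-trans-epoxide, fixing the C2–O centre and the sense of the later inversion at C3.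

Step 2
Reactants: 2 [(2S,3S)-3-methyloxiran-2-yl]methanol; 3 vinylmagnesium bromide
Product: 4 (2R,3S)-2-ethenylbutane-1,3-diol
Conditions: 3 (3 equiv), CuI (10 mol%), THF/Et2O, -40 to -20 °C; aq NH4Cl; crude diol stirred with NaIO4 in THF/H2O to cleave the 1,2-diol isomer
Reagents that add atoms: none
Why: Copper-catalysed Grignard opening of a 2,3-epoxy alcohol, in which the vinyl copper species attacks the oxirane carbon next to the carbinol by SN2 with inversion to give the 1,3-diol, so the trans-epoxide maps onto the C2/C3 relationship of the target (O and C10 syn on the zigzag chain CH3–C2–C3–C4).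

Step 3
Reactants: 4 (2R,3S)-2-ethenylbutane-1,3-diol
Product: 5 (2S,3R)-3-[(tert-butyldiphenylsilyl)oxymethyl]pent-4-en-2-ol
Conditions: TBDPSCl (1.05 equiv), imidazole, CH2Cl2, 0 °C
Reagents that add atoms: tert-butyldiphenylsilyl chloride, CC(C)(C)[Si](Cl)(c1ccccc1)c1ccccc1
Why: Sterically controlled silylation takes the primary C10 hydroxyl only, and TBDPS is chosen because it must outlast the acid of step 11, where a free C10 hydroxyl would compete for C6 and C9.

Step 4
Reactants: 5 (2S,3R)-3-[(tert-butyldiphenylsilyl)oxymethyl]pent-4-en-2-ol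
Product: 6 (3R,4S)-3-[(tert-butyldiphenylsilyl)oxymethyl]-4-(triethylsilyloxy)pent-1-ene
Conditions: TESCl, imidazole, DMAP (cat), CH2Cl2, 0 °C to rt
Reagents that add atoms: chlorotriethylsilane, CC[Si](Cl)(CC)CC
Why: Standard silylation of the remaining secondary alcohol gives the most acid-labile silyl ether of the set, which is what later allows the C2 hydroxyl to be released alone.

Step 5
Reactants: 6 (3R,4S)-3-[(tert-butyldiphenylsilyl)oxymethyl]-4-(triethylsilyloxy)pent-1-ene; 7 (E)-crotonaldehyde
Product: 8 (4R,5S,E)-4-[(tert-butyldiphenylsilyl)oxymethyl]-5-(triethylsilyloxy)hex-2-enal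
Conditions: 7 (5 equiv), second-generation Hoveyda-Grubbs catalyst RuCl2(H2IMes)(=CH-C6H4-2-OiPr) (5 mol%), CH2Cl2, 40 °C
Reagents that add atoms: none
Why: Olefin cross metathesis of a terminal, allylically branched alkene that homodimerises slowly with an electron-poor enal used in excess is driven by loss of propene and should give the E-enal under neutral conditions that leave C3 untouched.

Step 6
Reactants: 9 methyl 3,3-dimethoxypropanoate
Product: 10 methyl 3-oxopropanoate (methyl formylacetate, present mainly as its hydrogen-bonded enol)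
Conditions: 2 M aq HCl, THF, rt; extraction into CH2Cl2, drying, use on the same day
Reagents that add atoms: water, O
Why: Acid-catalysed acetal hydrolysis frees the formyl group, and immediate use avoids the self-condensation to which the product is prone.

Step 7
Reactants: 8 (4R,5S,E)-4-[(tert-butyldiphenylsilyl)oxymethyl]-5-(triethylsilyloxy)hex-2-enal; 10 methyl 3-oxopropanoate
Product: 12 methyl (4S)-4-[(2R,3S)-1-(tert-butyldiphenylsilyloxy)-3-(triethylsilyloxy)butan-2-yl]-2-oxo-3,4-dihydro-2H-pyran-5-carboxylate, via unsaturated acyl azolium 11 (not isolated)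
Conditions: (5aS,10bR)-2-mesityl-5a,10b-dihydro-4H,6H-indeno[2,1-b][1,2,4]triazolo[4,3-d][1,4]oxazin-2-ium tetrafluoroborate (10 mol%), DBU (20 mol%), 3,3',5,5'-tetra-tert-butyl-4,4'-diphenoquinone (1.2 equiv), 4 Å MS, toluene, rt; 10 (1.5 equiv) added by syringe pump over 4 h
Reagents that add atoms: none
Why: The carbene adds to the formyl group of 8 and the diphenoquinone oxidises the resulting enaminol to the α,β-unsaturated acyl azolium 11, whose C4 takes up the enol of 10 (conjugate addition, or addition at C9 followed by a [3,3] shift) to make C4–C5. After proton transfer the C6 enol oxygen attacks the acyl azolium carbonyl C9 in a 6-exo-trig acylation that closes ring B and releases the carbene. The closest known reaction is the oxidative carbene-catalysed [3+3] annulation of enals with β-keto esters and 1,3-diketones to 3,4-dihydropyran-2-ones, and the union of a formylacetate enolate with an unsaturated acyl azolium is known from the carbene-catalysed rearrangement of enoyl enol esters. C4 becomes S through attack on its Re face (C8 > C3 > H), and this is put under catalyst control, the indane wall covering the Si face, because the E-enal has little 1,3-allylic strain and its own bias is small: a Felkin-type array (C2 branch anti to the nucleophile, C3–H outside) opens the Re face, whereas the rotamer with C3–H eclipsing the alkene opens the Si face. Regioselectivity comes from 10 itself, since of its two carbonyl groups only the aldehyde gives an enol oxygen able to acylate, so the ring oxygen can only end on C6. Chemoselectivity between the two aldehydes is needed and rests on 10 being a hydrogen-bonded enol held at low concentration by slow addition while 8 is a free enal, and any C4 epimer formed is a diastereomer that chromatography removes.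

Step 8
Reactants: 13 hydroxytyrosol (4-(2-hydroxyethyl)benzene-1,2-diol)
Product: 14 1,2-bis(tert-butyldimethylsilyloxy)-4-[2-(tert-butyldimethylsilyloxy)ethyl]benzene
Conditions: TBSCl (3.5 equiv), imidazole, DMF, rt
Reagents that add atoms: tert-butyldimethylsilyl chloride, CC(C)(C)[Si](C)(C)Cl
Why: Exhaustive silylation with excess chlorosilane and imidazole caps both phenols and the primary alcohol and protects the catechol from oxidation.

Step 9
Reactants: 14 1,2-bis(tert-butyldimethylsilyloxy)-4-[2-(tert-butyldimethylsilyloxy)ethyl]benzene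
Product: 15 2-[3,4-bis(tert-butyldimethylsilyloxy)phenyl]ethanol
Conditions: AcOH/THF/H2O (3:1:1), rt
Reagents that add atoms: none
Why: Acid hydrolysis distinguishes the silyl ethers because the alkyl ether oxygen is protonated far more readily than the aryl ether oxygens, so only the primary alcohol is released.

Step 10
Reactants: 12 methyl (4S)-4-[(2R,3S)-1-(tert-butyldiphenylsilyloxy)-3-(triethylsilyloxy)butan-2-yl]-2-oxo-3,4-dihydro-2H-pyran-5-carboxylate; 15 2-[3,4-bis(tert-butyldimethylsilyloxy)phenyl]ethanol
Product: 16 1-{2-[3,4-bis(tert-butyldimethylsilyloxy)phenyl]ethyl} 5-methyl (3S)-3-[(2R,3S)-1-(tert-butyldiphenylsilyloxy)-3-(triethylsilyloxy)butan-2-yl]-4-formylpentanedioate (C5 epimers in equilibrium with the enol)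
Conditions: 15 (1.1 equiv), DMAP (20 mol%), CH2Cl2, rt
Reagents that add atoms: none
Why: DMAP-catalysed alcoholysis of an enol ester should run at room temperature because the leaving group at C9 is the stabilised enolate of a formylacetate, and it installs the hydroxytyrosol arm while unmasking the C6 formyl group without touching C2, C3 or C4.

Step 11
Reactants: 16 ring-opened formyl diester
Product: 19 methyl (2S,3R,4S)-4-(2-{2-[3,4-bis(tert-butyldimethylsilyloxy)phenyl]ethoxy}-2-oxoethyl)-3-[(tert-butyldiphenylsilyl)oxymethyl]-2-methyl-3,4-dihydro-2H-pyran-5-carboxylate, via hydroxy aldehyde 17 (not isolated), via lactol 18 (not isolated)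
Conditions: CSA (10 mol%), THF/H2O (10:1), 0 °C to rt; solvent change to toluene, CSA (5 mol%), 4 Å MS, 40 °C
Reagents that add atoms: none
Why: Mild acid hydrolyses the secondary triethylsilyl ether well before the TBDPS and aryl TBS ethers, the C2 hydroxyl adds to the C6 formyl group (6-exo-trig hemiacetal) and acid-catalysed loss of water gives the ester-conjugated enol ether of ring A, the same hydroxyl-onto-acyl closure as in the acyl-lactone rearrangement.

Step 12
Reactants: 19 fully silylated dihydropyran
Product: 20 methyl (2S,3R,4S)-4-{2-[2-(3,4-dihydroxyphenyl)ethoxy]-2-oxoethyl}-3-(hydroxymethyl)-2-methyl-3,4-dihydro-2H-pyran-5-carboxylate (target)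
Conditions: HF·pyridine, extra pyridine, THF, 0 °C to rt, polyethylene vessel, argon; pH 7 buffer work-up
Reagents that add atoms: none
Why: Fluoride-driven cleavage of all three silyl ethers is run under weakly acidic buffered conditions rather than with basic TBAF, because an alkoxide at C10 could lactonise onto C9 and a catecholate would oxidise in air.

**Compound list**
1 | (E)-but-2-en-1-ol | C/C=C/CO | starting material
2 | [(2S,3S)-3-methyloxiran-2-yl]methanol | C[C@@H]1O[C@H]1CO | intermediate
3 | vinylmagnesium bromide | C=C[Mg]Br | starting material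
4 | (2R,3S)-2-ethenylbutane-1,3-diol | C[C@H](O)[C@@H](CO)C=C | intermediate
5 | (2S,3R)-3-[(tert-butyldiphenylsilyl)oxymethyl]pent-4-en-2-ol | C[C@H](O)[C@@H](CO[Si](c1ccccc1)(c1ccccc1)C(C)(C)C)C=C | intermediate
6 | (3R,4S)-3-[(tert-butyldiphenylsilyl)oxymethyl]-4-(triethylsilyloxy)pent-1-ene | CC[Si](CC)(CC)O[C@@H](C)[C@@H](CO[Si](c1ccccc1)(c1ccccc1)C(C)(C)C)C=C | intermediate
7 | (E)-crotonaldehyde | C/C=C/C=O | starting material
8 | (4R,5S,E)-4-[(tert-butyldiphenylsilyl)oxymethyl]-5-(triethylsilyloxy)hex-2-enal | CC[Si](CC)(CC)O[C@@H](C)[C@@H](CO[Si](c1ccccc1)(c1ccccc1)C(C)(C)C)/C=C/C=O | intermediate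
9 | methyl 3,3-dimethoxypropanoate | COC(=O)CC(OC)OC | starting material
10 | methyl 3-oxopropanoate (methyl formylacetate) | COC(=O)CC=O | intermediate
11 | α,β-unsaturated acyl azolium from 8 and the (5aS,10bR)-carbene (cation shown) | Cc1cc(C)c(c(C)c1)[n+]1c(C(=O)/C=C/[C@H](CO[Si](c4ccccc4)(c4ccccc4)C(C)(C)C)[C@H](C)O[Si](CC)(CC)CC)n2c(n1)CO[C@H]1Cc3ccccc3[C@@H]21 | intermediate (not isolated)
12 | methyl (4S)-4-[(2R,3S)-1-(tert-butyldiphenylsilyloxy)-3-(triethylsilyloxy)butan-2-yl]-2-oxo-3,4-dihydro-2H-pyran-5-carboxylate | CC[Si](CC)(CC)O[C@@H](C)[C@@H](CO[Si](c1ccccc1)(c1ccccc1)C(C)(C)C)[C@@H]1CC(=O)OC=C1C(=O)OC | intermediate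
13 | hydroxytyrosol | OCCc1ccc(O)c(O)c1 | starting material
14 | 1,2-bis(tert-butyldimethylsilyloxy)-4-[2-(tert-butyldimethylsilyloxy)ethyl]benzene | CC(C)(C)[Si](C)(C)OCCc1ccc(O[Si](C)(C)C(C)(C)C)c(O[Si](C)(C)C(C)(C)C)c1 | intermediate
15 | 2-[3,4-bis(tert-butyldimethylsilyloxy)phenyl]ethanol | OCCc1ccc(O[Si](C)(C)C(C)(C)C)c(O[Si](C)(C)C(C)(C)C)c1 | intermediate
16 | 1-{2-[3,4-bis(tert-butyldimethylsilyloxy)phenyl]ethyl} 5-methyl (3S)-3-[(2R,3S)-1-(tert-butyldiphenylsilyloxy)-3-(triethylsilyloxy)butan-2-yl]-4-formylpentanedioate | COC(=O)C(C=O)[C@@H](CC(=O)OCCc1ccc(O[Si](C)(C)C(C)(C)C)c(O[Si](C)(C)C(C)(C)C)c1)[C@H](CO[Si](c1ccccc1)(c1ccccc1)C(C)(C)C)[C@H](C)O[Si](CC)(CC)CC | intermediate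
17 | C2-hydroxy analogue of 16 (triethylsilyl group removed) | COC(=O)C(C=O)[C@@H](CC(=O)OCCc1ccc(O[Si](C)(C)C(C)(C)C)c(O[Si](C)(C)C(C)(C)C)c1)[C@H](CO[Si](c1ccccc1)(c1ccccc1)C(C)(C)C)[C@H](C)O | intermediate (not isolated)
18 | 6-hydroxytetrahydropyran (lactol) form of 17, (2S,3R,4S), C5 and C6 unassigned | COC(=O)C1C(O)O[C@@H](C)[C@@H](CO[Si](c2ccccc2)(c2ccccc2)C(C)(C)C)[C@@H]1CC(=O)OCCc1ccc(O[Si](C)(C)C(C)(C)C)c(O[Si](C)(C)C(C)(C)C)c1 | intermediate (not isolated)
19 | methyl (2S,3R,4S)-4-(2-{2-[3,4-bis(tert-butyldimethylsilyloxy)phenyl]ethoxy}-2-oxoethyl)-3-[(tert-butyldiphenylsilyl)oxymethyl]-2-methyl-3,4-dihydro-2H-pyran-5-carboxylate | COC(=O)C1=CO[C@@H](C)[C@@H](CO[Si](c2ccccc2)(c2ccccc2)C(C)(C)C)[C@@H]1CC(=O)OCCc1ccc(O[Si](C)(C)C(C)(C)C)c(O[Si](C)(C)C(C)(C)C)c1 | intermediate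
20 | methyl (2S,3R,4S)-4-{2-[2-(3,4-dihydroxyphenyl)ethoxy]-2-oxoethyl}-3-(hydroxymethyl)-2-methyl-3,4-dihydro-2H-pyran-5-carboxylate | COC(=O)C1=CO[C@@H](C)[C@@H](CO)[C@@H]1CC(=O)OCCc1ccc(O)c(O)c1 | target

**Step count**
Total step count: 12.
Longest linear sequence: 9 (steps 1, 2, 3, 4, 5, 7, 10, 11, 12).

**Steps most likely to fail**

1. Step 7. What may go wrong:
- The carbene or the oxidant may consume the formyl group of 10, or 10 may self-condense, faster than the hindered C4 of the acyl azolium is attacked.
- The base may remove the γ-proton at C3.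
- Face selection at C4 may be weak.

The fallback sets out from 8 (with 10) and returns at 12. It reaches the same reactive pair without oxidant and without free formylacetate in the catalytic step.
- Pinnick oxidation of 8 (NaClO2, NaH2PO4, 2-methylbut-2-ene) should give (4R,5S,E)-4-[(tert-butyldiphenylsilyl)oxymethyl]-5-(triethylsilyloxy)hex-2-enoic acid F1.
- Carbodiimide coupling (EDC, DMAP) of this acid with the enol of 10 should give (E)-3-methoxy-3-oxoprop-1-enyl (4R,5S,E)-4-[(tert-butyldiphenylsilyl)oxymethyl]-5-(triethylsilyloxy)hex-2-enoate F2.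
- The same chiral carbene then triggers the known rearrangement of enoyl enol esters. It cleaves the activated ester into acyl azolium and formylacetate enolate in equal amounts, and these recombine at C4 and lactonise to 12.

2. Step 11. What may go wrong:
- After loss of the triethylsilyl group the lactol may resist dehydration.
- Prolonged acid may let the C2 hydroxyl transesterify onto C9, with loss of the hydroxytyrosol arm.

The fallback sets out from 16 and returns at 19. It replaces acid dehydration by a base-induced elimination.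
- Pyridine-buffered HF·pyridine at 0 °C removes only the triethylsilyl group, and lactol 18 is isolated.
- MsCl and Et3N at 0 °C convert it into the lactol methanesulfonate F3.
- F3 loses methanesulfonate by E1cB through the acidic C5–H to give 19.

3. Step 10. What may go wrong:
- Acyl transfer may be slow.
- The alcohol or DMAP may add to C6 of the β-acyloxyacrylate by addition-elimination instead of attacking C9, which would waste 15.

The fallback sets out from 12 and returns at 19. It moves the ester bond formation to a conventional coupling.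
- Hydrolysis of 12 (NaHCO3, THF/H2O) should give (3S)-3-[(2R,3S)-1-(tert-butyldiphenylsilyloxy)-3-(triethylsilyloxy)butan-2-yl]-4-formyl-5-methoxy-5-oxopentanoic acid F4. Attack of water at C9 or at C6 leads to this same product.
- The acid conditions of step 11 should close ring A to {(2S,3R,4S)-3-[(tert-butyldiphenylsilyl)oxymethyl]-5-(methoxycarbonyl)-2-methyl-3,4-dihydro-2H-pyran-4-yl}acetic acid F5.
- Steglich esterification (EDC, DMAP) of this acid with 15 gives 19.

**Further compounds**
F1 | step 7 | (4R,5S,E)-4-[(tert-butyldiphenylsilyl)oxymethyl]-5-(triethylsilyloxy)hex-2-enoic acid | CC[Si](CC)(CC)O[C@@H](C)[C@@H](CO[Si](c1ccccc1)(c1ccccc1)C(C)(C)C)/C=C/C(=O)O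
F2 | step 7 | (E)-3-methoxy-3-oxoprop-1-enyl (4R,5S,E)-4-[(tert-butyldiphenylsilyl)oxymethyl]-5-(triethylsilyloxy)hex-2-enoate | CC[Si](CC)(CC)O[C@@H](C)[C@@H](CO[Si](c1ccccc1)(c1ccccc1)C(C)(C)C)/C=C/C(=O)O/C=C/C(=O)OC
F3 | step 11 | lactol methanesulfonate of 18 | COC(=O)C1C(OS(C)(=O)=O)O[C@@H](C)[C@@H](CO[Si](c2ccccc2)(c2ccccc2)C(C)(C)C)[C@@H]1CC(=O)OCCc1ccc(O[Si](C)(C)C(C)(C)C)c(O[Si](C)(C)C(C)(C)C)c1
F4 | step 10 | (3S)-3-[(2R,3S)-1-(tert-butyldiphenylsilyloxy)-3-(triethylsilyloxy)butan-2-yl]-4-formyl-5-methoxy-5-oxopentanoic acid | COC(=O)C(C=O)[C@@H](CC(=O)O)[C@H](CO[Si](c1ccccc1)(c1ccccc1)C(C)(C)C)[C@H](C)O[Si](CC)(CC)CC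
F5 | step 10 | {(2S,3R,4S)-3-[(tert-butyldiphenylsilyl)oxymethyl]-5-(methoxycarbonyl)-2-methyl-3,4-dihydro-2H-pyran-4-yl}acetic acid | COC(=O)C1=CO[C@@H](C)[C@@H](CO[Si](c2ccccc2)(c2ccccc2)C(C)(C)C)[C@@H]1CC(=O)O
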